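## Retrosynthetic overview

- The target is reached from hydroquinone 17, which carries the C8 oxygen as a benzyl ether. Hydrogenolysis of that ether and a single Ag2O oxidation reveal the quinone last.
- The six-membered carbocycle of the quinone is formed by thermal ring expansion of a 4-alkenyl-4-hydroxycyclobutenone: 4π opening, then 6π closure between the ketene carbon (future C1=O) and the vinyl CH2 (future C6–H). The enabling feature is that the quinone's O=C1–C2(OMe)=C3(OMe)–C4=O array is dimethyl squarate carried over intact, while C5 (bearing chroman C3) and C6–H are a 1,1-disubstituted vinyl group.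
- The cyclobutenone comes from dimethyl squarate and a 1-(chroman-3-yl)vinyllithium, made by Shapiro reaction of the trisylhydrazone of (R)-3-acetylchroman (from the acid via its Weinreb amide).
- The C3 stereocentre comes from asymmetric hydrogenation of a 2H-chromene-3-carboxylic acid. The pyran ring comes from oxa-Michael/aldol annulation of a salicylaldehyde with acrolein.
- Ring A is bought as 2-hydroxy-3,4-dimethoxybenzaldehyde and adjusted by benzylation, Dakin-type oxidation and ortho-formylation. Ring order: ring A (bought), pyran ring (step 4), quinone ring (step 11, at the hydroquinone level; oxidised in step 12).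

Key step: step 11

Assumption: in step 6 the (S)-configured ligand is assigned to the (R)-acid by analogy with the hydrogenation of tiglic acid by the same catalyst family; if the sense proves opposite, the antipodal ligand is used and nothing else changes.

## Route

Step 1
Reactants: 1 2-hydroxy-3,4-dimethoxybenzaldehyde
Product: 2 2-(benzyloxy)-3,4-dimethoxybenzaldehyde
Conditions: BnBr, K2CO3, DMF, 25 → 60 °C
Reagents that add atoms: benzyl bromide, BrCc1ccccc1
Why: Williamson ether synthesis on the phenoxide of 1 masks the oxygen that becomes the C8 hydroxyl as a benzyl ether, which tolerates organolithium and heat and leaves by hydrogenolysis.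

Step 2
Reactants: 2 2-(benzyloxy)-3,4-dimethoxybenzaldehyde
Product: 4 2-(benzyloxy)-3,4-dimethoxyphenol, via aryl formate 3 (not isolated)
Conditions: mCPBA, CH2Cl2, 0 → 25 °C; then Et3N (cat.), MeOH, 25 °C
Reagents that add atoms: 3-chloroperbenzoic acid, OOC(=O)c1cccc(Cl)c1
Why: Baeyer–Villiger (Dakin-type) oxidation, in which the electron-rich aryl group carrying ortho and para alkoxy donors migrates to give formate 3, which methanol cleaves to the phenol.

Step 3
Reactants: 4 2-(benzyloxy)-3,4-dimethoxyphenol
Product: 5 3-(benzyloxy)-2-hydroxy-4,5-dimethoxybenzaldehyde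
Conditions: MgCl2, Et3N, (CH2O)n, MeCN, reflux
Reagents that add atoms: paraformaldehyde (as formaldehyde), C=O
Why: Casnati–Skattebøl magnesium-mediated ortho-formylation delivers formaldehyde within the magnesium phenoxide to the only free ortho position, and a second formaldehyde oxidises the benzylic alkoxide to the aldehyde.

Step 4
Reactants: 5 3-(benzyloxy)-2-hydroxy-4,5-dimethoxybenzaldehyde
Product: 6 8-(benzyloxy)-6,7-dimethoxy-2H-chromene-3-carbaldehyde
Conditions: acrolein, K2CO3, 1,4-dioxane, reflux
Reagents that add atoms: acrolein, C=CC=O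
Why: oxa-Michael addition of the phenoxide to acrolein followed by intramolecular aldol condensation onto the aryl aldehyde is the standard 2H-chromene annulation of salicylaldehydes and closes the pyran ring.

Step 5
Reactants: 6 8-(benzyloxy)-6,7-dimethoxy-2H-chromene-3-carbaldehyde
Product: 7 8-(benzyloxy)-6,7-dimethoxy-2H-chromene-3-carboxylic acid
Conditions: NaClO2, NaH2PO4, 2-methyl-2-butene, t-BuOH/H2O, 25 °C
Reagents that add atoms: sodium chlorite, [Na+].[O-]Cl=O
Why: Pinnick oxidation converts the enal to the acid without touching the alkene, and the alkene scavenger removes hypochlorous acid before it can chlorinate the electron-rich arene.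

Step 6
Reactants: 7 8-(benzyloxy)-6,7-dimethoxy-2H-chromene-3-carboxylic acid
Product: 8 (3R)-8-(benzyloxy)-6,7-dimethoxychroman-3-carboxylic acid
Conditions: Ru(OAc)2[(S)-H8-BINAP] (1 mol%), H2 (5 atm), MeOH, 25 °C
Reagents that add atoms: none
Why: Noyori-type carboxylate-directed asymmetric hydrogenation of a trisubstituted acrylic acid, in which the ruthenium carboxylate chelate held in the chiral diphosphine pocket delivers hydrogen to one face of C3=C4 and so sets the C3 stereocentre under catalyst control, leaving the benzyl ether intact.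

Step 7
Reactants: 8 (3R)-8-(benzyloxy)-6,7-dimethoxychroman-3-carboxylic acid
Product: 9 (3R)-8-(benzyloxy)-N-methoxy-6,7-dimethoxy-N-methylchroman-3-carboxamide
Conditions: CDI, CH2Cl2, 25 °C; then MeNH(OMe)·HCl, 25 °C
Reagents that add atoms: N,O-dimethylhydroxylamine hydrochloride, CNOC.Cl
Why: amide formation through the acyl imidazolide gives the Weinreb amide under near-neutral conditions that should not enolise the C3 centre.

Step 8
Reactants: 9 (3R)-8-(benzyloxy)-N-methoxy-6,7-dimethoxy-N-methylchroman-3-carboxamide
Product: 10 1-[(3R)-8-(benzyloxy)-6,7-dimethoxychroman-3-yl]ethan-1-one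
Conditions: MeMgBr, THF, 0 °C; cold aq. NH4Cl
Reagents that add atoms: methylmagnesium bromide, C[Mg]Br
Why: Weinreb ketone synthesis, in which the chelated tetrahedral adduct survives until the cold, weakly acidic quench, so the ketone is never exposed to base and neither over-addition nor C3 epimerisation or retro-oxa-Michael opening is expected.

Step 9
Reactants: 10 1-[(3R)-8-(benzyloxy)-6,7-dimethoxychroman-3-yl]ethan-1-one
Product: 11 N'-{(1E)-1-[(3S)-8-(benzyloxy)-6,7-dimethoxychroman-3-yl]ethylidene}-2,4,6-triisopropylbenzenesulfonohydrazide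
Conditions: 2,4,6-triisopropylbenzenesulfonohydrazide, THF, 25 °C
Reagents that add atoms: 2,4,6-triisopropylbenzenesulfonohydrazide, NNS(=O)(=O)c1c(C(C)C)cc(C(C)C)cc1C(C)C
Why: base-free condensation of a methyl ketone with an arenesulfonylhydrazide should give mainly the E hydrazone, sulfonamide syn to the methyl group, without disturbing the adjacent stereocentre.

Step 10
Reactants: 11 N'-{(1E)-1-[(3S)-8-(benzyloxy)-6,7-dimethoxychroman-3-yl]ethylidene}-2,4,6-triisopropylbenzenesulfonohydrazide; 12 dimethyl squarate (3,4-dimethoxycyclobut-3-ene-1,2-dione)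
Product: 14 4-{1-[(3S)-8-(benzyloxy)-6,7-dimethoxychroman-3-yl]vinyl}-4-hydroxy-2,3-dimethoxycyclobut-2-en-1-one (both epimers at the carbinol carbon), via vinyllithium 13 (not isolated)
Conditions: n-BuLi (2.1 equiv), THF, −78 → 0 °C (N2 evolution), then −78 °C; 12, THF, −78 °C; aq. NH4Cl at −78 °C
Reagents that add atoms: none
Why: Shapiro reaction, in which syn-directed deprotonation of the methyl group and loss of sulfinate and N2 give the 1-substituted vinyllithium 13 with the C3–H bond untouched, followed by the usual 1,2-addition of an organolithium to one carbonyl of a squaric ester; the new carbinol centre forms unselectively but is destroyed in step 11.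

Step 11
Reactants: 14 4-{1-[(3S)-8-(benzyloxy)-6,7-dimethoxychroman-3-yl]vinyl}-4-hydroxy-2,3-dimethoxycyclobut-2-en-1-one
Product: 17 5-[(3S)-8-(benzyloxy)-6,7-dimethoxychroman-3-yl]-2,3-dimethoxybenzene-1,4-diol, via dienylketene 15 (not isolated), via cyclohexadienone 16 (not isolated)
Conditions: p-xylene (degassed), 138 °C, argon; concentration under argon, crude 17 taken on directly
Reagents that add atoms: none
Why: Heating opens the cyclobutenone C1–C4 bond in a conrotatory 4π electrocyclic ring opening in which the hydroxyl, as the donor substituent, rotates outward, so the 1-(chroman-3-yl)vinyl group lies cis to the ketene in the (Z)-dienylketene 15. A thermal disrotatory 6π electrocyclisation then joins the ketene carbon to the unsubstituted vinyl CH2 terminus, closing the six-membered carbocycle, and the cyclohexa-2,4-dienone 16 aromatises by tautomerisation to hydroquinone 17, which is kept at this oxidation level under argon because the next step is reductive. The closest known reaction type is the Moore–Liebeskind ring expansion of 4-alkenyl-4-hydroxycyclobutenones derived from squaric esters to hydroquinones. No stereocentre is created; the C3 centre is a spectator because its C–H bond lies outside both pericyclic arrays and no base is present. The step needs outward rotation of the hydroxyl, secured by the torquoselectivity of an oxygen donor on the breaking bond, and a single regiochemistry, secured because only the CH2 terminus of the 1,1-disubstituted alkene can reach the ketene carbon; this fixes H at C6, the chroman at C5 and the squarate methoxy groups at C2 and C3.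

Step 12
Reactants: 17 5-[(3S)-8-(benzyloxy)-6,7-dimethoxychroman-3-yl]-2,3-dimethoxybenzene-1,4-diol
Product: 19 CNP0269725.1 (5-[(3S)-8-hydroxy-6,7-dimethoxychroman-3-yl]-2,3-dimethoxy-1,4-benzoquinone), via debenzylated hydroquinone 18 (not isolated)
Conditions: H2 (1 atm), Pd/C (10%), EtOAc, 25 °C; filtration under argon; then Ag2O, MgSO4, Et2O, 25 °C
Reagents that add atoms: none
Why: catalytic hydrogenolysis cleaves the aryl benzyl ether of 17 without touching the hydroquinone or the C3 centre, and brief base-free Ag2O oxidation of triol 18 then dehydrogenates only the para-dihydroxy ring to the quinone, since the ring A monophenol is far harder to oxidise and the absence of base prevents epimerisation through a quinone methide.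

## Compound list

1 | 2-hydroxy-3,4-dimethoxybenzaldehyde | COc1ccc(C=O)c(O)c1OC | starting material
2 | 2-(benzyloxy)-3,4-dimethoxybenzaldehyde | COc1ccc(C=O)c(OCc2ccccc2)c1OC | intermediate
3 | 2-(benzyloxy)-3,4-dimethoxyphenyl formate | COc1ccc(OC=O)c(OCc2ccccc2)c1OC | intermediate
4 | 2-(benzyloxy)-3,4-dimethoxyphenol | COc1ccc(O)c(OCc2ccccc2)c1OC | intermediate
5 | 3-(benzyloxy)-2-hydroxy-4,5-dimethoxybenzaldehyde | COc1cc(C=O)c(O)c(OCc2ccccc2)c1OC | intermediate
6 | 8-(benzyloxy)-6,7-dimethoxy-2H-chromene-3-carbaldehyde | COc1cc2C=C(C=O)COc2c(OCc3ccccc3)c1OC | intermediate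
7 | 8-(benzyloxy)-6,7-dimethoxy-2H-chromene-3-carboxylic acid | COc1cc2C=C(C(=O)O)COc2c(OCc3ccccc3)c1OC | intermediate
8 | (3R)-8-(benzyloxy)-6,7-dimethoxychroman-3-carboxylic acid | OC(=O)[C@H]1COc2c(OCc3ccccc3)c(OC)c(OC)cc2C1 | intermediate
9 | (3R)-8-(benzyloxy)-N-methoxy-6,7-dimethoxy-N-methylchroman-3-carboxamide | CON(C)C(=O)[C@H]1COc2c(OCc3ccccc3)c(OC)c(OC)cc2C1 | intermediate
10 | 1-[(3R)-8-(benzyloxy)-6,7-dimethoxychroman-3-yl]ethan-1-one | CC(=O)[C@H]1COc2c(OCc3ccccc3)c(OC)c(OC)cc2C1 | intermediate
11 | N'-{(1E)-1-[(3S)-8-(benzyloxy)-6,7-dimethoxychroman-3-yl]ethylidene}-2,4,6-triisopropylbenzenesulfonohydrazide | C/C(=N\NS(=O)(=O)c1c(C(C)C)cc(C(C)C)cc1C(C)C)[C@H]1COc2c(OCc3ccccc3)c(OC)c(OC)cc2C1 | intermediate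
12 | dimethyl squarate (3,4-dimethoxycyclobut-3-ene-1,2-dione) | COC1=C(OC)C(=O)C1=O | starting material
13 | {1-[(3S)-8-(benzyloxy)-6,7-dimethoxychroman-3-yl]vinyl}lithium | [Li]C(=C)[C@H]1COc2c(OCc3ccccc3)c(OC)c(OC)cc2C1 | intermediate
14 | 4-{1-[(3S)-8-(benzyloxy)-6,7-dimethoxychroman-3-yl]vinyl}-4-hydroxy-2,3-dimethoxycyclobut-2-en-1-one (both epimers at the carbinol carbon) | COC1=C(OC)C(O)(C(=C)[C@H]2COc3c(OCc4ccccc4)c(OC)c(OC)cc3C2)C1=O | intermediate
15 | (3Z)-5-[(3S)-8-(benzyloxy)-6,7-dimethoxychroman-3-yl]-4-hydroxy-2,3-dimethoxyhexa-1,3,5-trien-1-one (dienylketene) | COC(=C=O)/C(OC)=C(/O)C(=C)[C@H]1COc2c(OCc3ccccc3)c(OC)c(OC)cc2C1 | intermediate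
16 | 5-[(3S)-8-(benzyloxy)-6,7-dimethoxychroman-3-yl]-4-hydroxy-2,3-dimethoxycyclohexa-2,4-dien-1-one | COC1=C(OC)C(O)=C([C@H]2COc3c(OCc4ccccc4)c(OC)c(OC)cc3C2)CC1=O | intermediate
17 | 5-[(3S)-8-(benzyloxy)-6,7-dimethoxychroman-3-yl]-2,3-dimethoxybenzene-1,4-diol | COc1c(OC)c(O)c([C@H]2COc3c(OCc4ccccc4)c(OC)c(OC)cc3C2)cc1O | intermediate
18 | 5-[(3S)-8-hydroxy-6,7-dimethoxychroman-3-yl]-2,3-dimethoxybenzene-1,4-diol | COc1c(OC)c(O)c([C@H]2COc3c(O)c(OC)c(OC)cc3C2)cc1O | intermediate
19 | CNP0269725.1, 5-[(3S)-8-hydroxy-6,7-dimethoxy-3,4-dihydro-2H-chromen-3-yl]-2,3-dimethoxycyclohexa-2,5-diene-1,4-dione | COC1=C(OC)C(=O)C([C@H]2COc3c(cc(OC)c(OC)c3O)C2)=CC1=O | target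

## Step count and risks

Total step count: 12. Longest linear sequence: 12 steps, from 1 to 19; dimethyl squarate 12 enters at step 10.

Steps most likely to fail:

1. Step 10. The metalation may be incomplete or misdirected (deprotonation on the ring side of the hydrazone or at the benzylic OCH2Ph position), the C3 configuration may erode, or the vinyllithium may be protonated before it meets the squarate. The fallback replaces the Shapiro reaction by halogen–lithium exchange and sets out from 9. Reduction with i-Bu2AlH (THF, −78 °C) should give (3R)-8-(benzyloxy)-6,7-dimethoxychroman-3-carbaldehyde F1. Ohira–Bestmann homologation (dimethyl (1-diazo-2-oxopropyl)phosphonate, K2CO3, MeOH, 0 °C) should give (3S)-8-(benzyloxy)-3-ethynyl-6,7-dimethoxychroman F2. Markovnikov bromoboration with B-bromo-9-BBN (CH2Cl2, 0 °C) and protodeboronation with AcOH should give (3R)-8-(benzyloxy)-3-(1-bromovinyl)-6,7-dimethoxychroman F3. Exchange with t-BuLi (2 equiv, Et2O, −78 °C) generates vinyllithium 13 within seconds, and addition to 12 returns to the route at 14.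

2. Step 11. After ring opening, the free hydroxyl may add to the ketene (furanone formation), the substrate may decompose before the 6π closure, or the electron-rich hydroquinone may oxidise in air during handling. The fallback runs the ring expansion on a silyl ether and sets out from 14. Silylation (Et3SiCl, Et3N, DMAP cat., CH2Cl2, 0 °C) should give 4-{1-[(3S)-8-(benzyloxy)-6,7-dimethoxychroman-3-yl]vinyl}-2,3-dimethoxy-4-(triethylsilyloxy)cyclobut-2-en-1-one F4, in which the oxygen cannot trap the ketene but still rotates outward. Thermolysis (PhMe, 110 °C) should give 5-[(3S)-8-(benzyloxy)-6,7-dimethoxychroman-3-yl]-2,3-dimethoxy-4-(triethylsilyloxy)phenol F5, a monosilyl ether that should be far less air-sensitive. Desilylation with Bu4NF buffered with AcOH (degassed THF, 0 °C) returns to the route at 17, which is taken directly into step 12.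

3. Step 6. Facial discrimination may be insufficient, or the sense of induction may be opposite to the assumed one. The fallback replaces catalyst control by classical resolution and sets out from 7. Achiral hydrogenation ([Rh(cod)(dppb)]BF4, H2, Et3N, MeOH) should give racemic 8-(benzyloxy)-6,7-dimethoxychroman-3-carboxylic acid F6. Fractional crystallisation with 1-phenylethylamine (the enantiomer whose salt with the (3R)-acid is the less soluble one, chosen by trial) should give 1-phenylethylammonium (3R)-8-(benzyloxy)-6,7-dimethoxychroman-3-carboxylate F7. Acidification (aq. HCl, EtOAc) returns to the route at 8.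

Further compounds

F1 | step 10 | (3R)-8-(benzyloxy)-6,7-dimethoxychroman-3-carbaldehyde | O=C[C@H]1COc2c(OCc3ccccc3)c(OC)c(OC)cc2C1
F2 | step 10 | (3S)-8-(benzyloxy)-3-ethynyl-6,7-dimethoxychroman | C#C[C@H]1COc2c(OCc3ccccc3)c(OC)c(OC)cc2C1
F3 | step 10 | (3R)-8-(benzyloxy)-3-(1-bromovinyl)-6,7-dimethoxychroman | C=C(Br)[C@H]1COc2c(OCc3ccccc3)c(OC)c(OC)cc2C1
F4 | step 11 | 4-{1-[(3S)-8-(benzyloxy)-6,7-dimethoxychroman-3-yl]vinyl}-2,3-dimethoxy-4-(triethylsilyloxy)cyclobut-2-en-1-one | COC1=C(OC)C(O[Si](CC)(CC)CC)(C(=C)[C@H]2COc3c(OCc4ccccc4)c(OC)c(OC)cc3C2)C1=O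
F5 | step 11 | 5-[(3S)-8-(benzyloxy)-6,7-dimethoxychroman-3-yl]-2,3-dimethoxy-4-(triethylsilyloxy)phenol | COc1c(OC)c(O[Si](CC)(CC)CC)c([C@H]2COc3c(OCc4ccccc4)c(OC)c(OC)cc3C2)cc1O
F6 | step 6 | racemic 8-(benzyloxy)-6,7-dimethoxychroman-3-carboxylic acid | OC(=O)C1COc2c(OCc3ccccc3)c(OC)c(OC)cc2C1
F7 | step 6 | 1-phenylethylammonium (3R)-8-(benzyloxy)-6,7-dimethoxychroman-3-carboxylate (amine stereochemistry not shown) | [O-]C(=O)[C@H]1COc2c(OCc3ccccc3)c(OC)c(OC)cc2C1.CC([NH3+])c1ccccc1
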